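**Plan**
- Retrosynthetic cuts: the five phenols are masked as MOM ethers. The side chain ring A–CH2–CH(OH)–C(CH3)=CH2 is traced back through an epoxy iodide and a (2R,3R)-epoxy alcohol to ring A–CH2–CH=C(CH3)–CH2OH. The ring A–CH2–ring B bridge is cut next, and the ring A–CH2(allyl) bond last.
- Enabling feature: the carbinol carbon lies next to the benzylic CH2 of ring A and carries a CH2=C(CH3) group. It is therefore C3 of a 1,3-transposed (E)-2-methylbut-2-en-1-ol unit. An oxirane oxygen placed on C3 becomes the target hydroxyl once the C2–O bond is broken reductively.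
- Forward order: both benzene rings are purchased. Ring B is acetylated, O-methylated and aminomethylated. Ring A is C-alkylated with a C5 allylic halide made from isoprene monoxide.
- The halves are joined through a ring B ortho-quinone methide, then MOM-protected and desilylated. The only ring formed is the temporary oxirane, which is opened again two steps later.
- Stereochemistry: the single (R) stereocentre comes from the D-(−)-tartrate ligand of the epoxidation. Its C–O bond is never broken afterwards.

Key step: step 10

Remark: 2-methyl-2-vinyloxirane (the monoepoxide of isoprene) is taken as purchased. Side-chain atoms are numbered C1 (CH2OH carbon), C2 (methyl-bearing carbon), C3 (carbon next to the benzylic CH2) and C4 (benzylic CH2).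

**Step 1**
Reactants: 1 2,4,6-trihydroxytoluene
Product: 2 1-(2,4,6-trihydroxy-3-methylphenyl)ethan-1-one
Conditions: Ac2O (1.0 equiv), BF3·OEt2 (medium), 80 °C; aq. work-up
Reagents that add atoms: acetic anhydride CC(=O)OC(C)=O
Why: Friedel–Crafts C-acylation at one of the two equivalent free carbons of a very electron-rich ring, in which the first acyl group deactivates the ring so that monoacylation should prevail.

**Step 2**
Reactants: 2 1-(2,4,6-trihydroxy-3-methylphenyl)ethan-1-one
Product: 3 1-(2,6-dihydroxy-4-methoxy-3-methylphenyl)ethan-1-one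
Conditions: Me2SO4 (1.0 equiv), K2CO3 (1.0 equiv), acetone, reflux
Reagents that add atoms: dimethyl sulfate COS(=O)(=O)OC
Why: Williamson-type O-methylation in which the hydroxyl para to the acetyl group reacts first, because it is the most acidic one and the only one that cannot hydrogen-bond to the carbonyl, while the hard electrophile favours oxygen over ring carbon.

**Step 3**
Reactants: 3 1-(2,6-dihydroxy-4-methoxy-3-methylphenyl)ethan-1-one; 4 formaldehyde
Product: 6 1-{3-[(dimethylamino)methyl]-2,6-dihydroxy-4-methoxy-5-methylphenyl}ethan-1-one, via (dimethylamino)methanol 5 (not isolated)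
Conditions: 37% aq. CH2O premixed with 40% aq. Me2NH, EtOH, rt
Reagents that add atoms: dimethylamine CNC
Why: Phenolic Mannich reaction at the only unsubstituted ring carbon, with premixing of amine and aldehyde keeping free formaldehyde low so that the symmetrical methylene-bis dimer should be suppressed.

**Step 4**
Reactants: 7 2-methyl-2-vinyloxirane (racemic)
Product: 9 (2E)-4-chloro-2-methylbut-2-en-1-ol, via trichlorotitanium alkoxide 8 (not isolated)
Conditions: TiCl4, CH2Cl2, −80 °C; 1 M aq. HCl quench
Reagents that add atoms: titanium tetrachloride Cl[Ti](Cl)(Cl)Cl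
Why: Lewis-acid-promoted SN2′ opening of a vinyl oxirane, in which chloride adds to the vinyl terminus of the s-trans conformer to give the E alkene and erase the oxirane stereocentre; any Z isomer must be removed by chromatography because it would lead to the opposite carbinol configuration later.

**Step 5**
Reactants: 9 (2E)-4-chloro-2-methylbut-2-en-1-ol
Product: 10 tert-butyl{[(2E)-4-chloro-2-methylbut-2-en-1-yl]oxy}dimethylsilane
Conditions: TBSCl, imidazole, CH2Cl2, 0 °C → rt
Reagents that add atoms: tert-butyldimethylsilyl chloride CC(C)(C)[Si](C)(C)Cl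
Why: Standard imidazole-mediated silylation of a primary alcohol, giving an ether that, unlike an acetate, should survive carbonate, liberated dimethylamine and NaH and can later be removed orthogonally to MOM.

**Step 6**
Reactants: 10 tert-butyl{[(2E)-4-chloro-2-methylbut-2-en-1-yl]oxy}dimethylsilane; 11 1-(2,4,6-trihydroxyphenyl)butan-1-one (2 equiv)
Product: 13 1-{3-[(2E)-4-(tert-butyldimethylsilyloxy)-3-methylbut-2-en-1-yl]-2,4,6-trihydroxyphenyl}butan-1-one, via allylic iodide 12 (not isolated)
Conditions: NaI (1.1 equiv), K2CO3, acetone, reflux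
Reagents that add atoms: none
Why: Finkelstein exchange followed by C-alkylation of the ambident acylphloroglucinol anion with the soft primary allylic iodide (SN2 at CH2, E alkene retained), as known for prenyl and geranyl halides, with the excess nucleophile limiting a second alkylation.

**Step 7**
Reactants: 6 1-{3-[(dimethylamino)methyl]-2,6-dihydroxy-4-methoxy-5-methylphenyl}ethan-1-one; 13 1-{3-[(2E)-4-(tert-butyldimethylsilyloxy)-3-methylbut-2-en-1-yl]-2,4,6-trihydroxyphenyl}butan-1-one
Product: 15 1-{3-[(3-acetyl-2,4-dihydroxy-6-methoxy-5-methylphenyl)methyl]-5-[(2E)-4-(tert-butyldimethylsilyloxy)-3-methylbut-2-en-1-yl]-2,4,6-trihydroxyphenyl}butan-1-one, via ring B ortho-quinone methide 14 (not isolated)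
Conditions: 1,4-dioxane, 80 °C, N2 stream
Reagents that add atoms: none
Why: Thermal loss of dimethylamine from the ortho-hydroxybenzylamine gives an ortho-quinone methide that is captured in a Michael-type addition by the only free ring carbon of 13, the established Mannich-base route to unsymmetrical methylene-bridged acylphloroglucinols.

**Step 8**
Reactants: 15 pentaphenol dimer (name as in step 7)
Product: 16 1-{3-[(3-acetyl-6-methoxy-2,4-bis(methoxymethoxy)-5-methylphenyl)methyl]-5-[(2E)-4-(tert-butyldimethylsilyloxy)-3-methylbut-2-en-1-yl]-2,4,6-tris(methoxymethoxy)phenyl}butan-1-one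
Conditions: NaH (6 equiv), MOMCl (7 equiv), DMF, 0 °C → rt
Reagents that add atoms: chloromethyl methyl ether COCCl
Why: Williamson-type O-alkylation of the pentaphenoxide with a hard electrophile that attacks oxygen rather than ring carbon, full deprotonation breaking the hydrogen bonds to both ketones and denying the bridge the proton source it needs to fragment.

**Step 9**
Reactants: 16 pentakis-MOM silyl ether (name as in step 8)
Product: 17 1-{3-[(3-acetyl-6-methoxy-2,4-bis(methoxymethoxy)-5-methylphenyl)methyl]-5-[(2E)-4-hydroxy-3-methylbut-2-en-1-yl]-2,4,6-tris(methoxymethoxy)phenyl}butan-1-one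
Conditions: n-Bu4NF, THF, 0 °C
Reagents that add atoms: none
Why: Fluoride-induced silyl ether cleavage, driven by the Si–F bond, frees the primary allylic alcohol while aryl MOM acetals, ketones and the E alkene are untouched.

**Step 10**
Reactants: 17 pentakis-MOM (E)-allylic alcohol (name as in step 9)
Product: 18 1-{3-[(3-acetyl-6-methoxy-2,4-bis(methoxymethoxy)-5-methylphenyl)methyl]-5-{[(2R,3R)-3-(hydroxymethyl)-3-methyloxiran-2-yl]methyl}-2,4,6-tris(methoxymethoxy)phenyl}butan-1-one
Conditions: Ti(OiPr)4 (0.2 equiv), D-(−)-diisopropyl tartrate (0.25 equiv), t-BuOOH (2 equiv, decane), 4 Å MS, CH2Cl2, −20 °C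
Reagents that add atoms: tert-butyl hydroperoxide CC(C)(C)OO
Why: Katsuki–Sharpless asymmetric epoxidation: the C1 hydroxyl of 17 and t-BuOOH exchange for isopropoxide on the dimeric titanium tartrate complex, and the titanium-activated peroxide oxygen is handed to the bound C2=C3 alkene in one concerted step that releases t-BuOH. The oxirane, the only ring formed, closes by this suprafacial [2+1] oxygen-atom transfer with both C–O bonds made on the same face, so the E geometry is translated into the trans relation of CH2OH and the benzylic CH2. Both new stereocentres are set by the ligand alone: D-(−)-tartrate steers oxygen to the C2-Si/C3-Re face and should give the (2R,3R)-epoxide, the mirror image of the (2S,3S) series obtained from (E)-allylic alcohols with L-(+)-tartrate, and 17 has no stereocentre that could oppose the catalyst. (E)-Trisubstituted primary allylic alcohols with a C2 methyl group are among the best substrate classes of this reaction. The selectivity needed is enantioface selection plus chemoselectivity, and both rest on the free primary hydroxyl, which ties the only alkene of 17 to titanium, while aryl ketones, MOM acetals and the aryl methyl ether do not react with the reagent at −20 °C; sieves, catalytic titanium and a non-acidic work-up guard the product against opening by a neighbouring acetal oxygen. C3 of 18 already holds the oxygen atom and the R configuration of the target carbinol.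

**Step 11**
Reactants: 18 (2R,3R)-epoxy alcohol (name as in step 10)
Product: 19 1-{3-[(3-acetyl-6-methoxy-2,4-bis(methoxymethoxy)-5-methylphenyl)methyl]-5-{[(2R,3S)-3-(iodomethyl)-3-methyloxiran-2-yl]methyl}-2,4,6-tris(methoxymethoxy)phenyl}butan-1-one
Conditions: I2, PPh3, imidazole, THF, 0 °C
Reagents that add atoms: iodine II
Why: Appel-type iodination (Garegg–Samuelsson conditions) in which iodide displaces the alkoxyphosphonium group at C1 by SN2, so neither oxirane carbon is touched (the quaternary carbon is now called S only because CH2I outranks the other oxirane carbon) and imidazole keeps the medium non-acidic.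

**Step 12**
Reactants: 19 epoxy iodide (name as in step 11)
Product: 21 1-{3-[(3-acetyl-6-methoxy-2,4-bis(methoxymethoxy)-5-methylphenyl)methyl]-5-[(2R)-2-hydroxy-3-methylbut-3-en-1-yl]-2,4,6-tris(methoxymethoxy)phenyl}butan-1-one, via iodozinc alkoxide 20 (not isolated)
Conditions: activated Zn dust, EtOH, 60 °C; aq. work-up
Reagents that add atoms: none
Why: Reductive opening of a 2,3-epoxy iodide (Boord-type elimination): zinc inserts into the C–I bond and the organozinc expels the C2–O bond, which creates CH2=C(CH3) and leaves the C3–O bond and its R configuration intact under neutral conditions.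

**Step 13**
Reactants: 21 pentakis-MOM isopropenyl carbinol (name as in step 12)
Product: 23 1-{3-[(3-acetyl-2,4-dihydroxy-6-methoxy-5-methylphenyl)methyl]-2,4,6-trihydroxy-5-[(2R)-2-hydroxy-3-methylbut-3-en-1-yl]phenyl}butan-1-one, via hexakis(trimethylsilyl) ether 22 (not isolated)
Conditions: TMSOTf (excess), 2,2'-bipyridyl (excess), MeCN, 0 °C → rt; then H2O, rt
Reagents that add atoms: none
Why: Silyl triflate–bipyridyl acetal cleavage, in which buffered TMSOTf turns each aryl MOM ether into an aryl silyl ether plus an N-(methoxymethyl)bipyridinium salt without free strong acid and water then hydrolyses all Si–O bonds, so that the allylic carbinol, the 1,1-disubstituted alkene and the methylene bridge meet neither strong acid nor base.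

**Compound list**
1 | 2,4,6-trihydroxytoluene | Cc1c(O)cc(O)cc1O | starting material
2 | 1-(2,4,6-trihydroxy-3-methylphenyl)ethan-1-one | CC(=O)c1c(O)cc(O)c(C)c1O | intermediate
3 | 1-(2,6-dihydroxy-4-methoxy-3-methylphenyl)ethan-1-one | CC(=O)c1c(O)cc(OC)c(C)c1O | intermediate
4 | formaldehyde | C=O | starting material
5 | (dimethylamino)methanol | CN(C)CO | intermediate
6 | 1-{3-[(dimethylamino)methyl]-2,6-dihydroxy-4-methoxy-5-methylphenyl}ethan-1-one | CC(=O)c1c(O)c(CN(C)C)c(OC)c(C)c1O | intermediate
7 | 2-methyl-2-vinyloxirane (racemic) | C=CC1(C)CO1 | starting material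
8 | trichloro{[(2E)-4-chloro-2-methylbut-2-en-1-yl]oxy}titanium | Cl[Ti](Cl)(Cl)OC/C(C)=C/CCl | intermediate
9 | (2E)-4-chloro-2-methylbut-2-en-1-ol | OC/C(C)=C/CCl | intermediate
10 | tert-butyl{[(2E)-4-chloro-2-methylbut-2-en-1-yl]oxy}dimethylsilane | CC(C)(C)[Si](C)(C)OC/C(C)=C/CCl | intermediate
11 | 1-(2,4,6-trihydroxyphenyl)butan-1-one | CCCC(=O)c1c(O)cc(O)cc1O | starting material
12 | tert-butyl{[(2E)-4-iodo-2-methylbut-2-en-1-yl]oxy}dimethylsilane | CC(C)(C)[Si](C)(C)OC/C(C)=C/CI | intermediate
13 | 1-{3-[(2E)-4-(tert-butyldimethylsilyloxy)-3-methylbut-2-en-1-yl]-2,4,6-trihydroxyphenyl}butan-1-one | CC(C)(C)[Si](C)(C)OC/C(C)=C/Cc1c(O)cc(O)c(C(=O)CCC)c1O | intermediate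
14 | 2-acetyl-3-hydroxy-5-methoxy-4-methyl-6-methylidenecyclohexa-2,4-dien-1-one (ring B ortho-quinone methide) | C=C1C(=O)C(C(C)=O)=C(O)C(C)=C1OC | intermediate
15 | pentaphenol dimer with (E)-TBS-oxy side chain | CC(C)(C)[Si](C)(C)OC/C(C)=C/Cc1c(O)c(Cc2c(O)c(C(C)=O)c(O)c(C)c2OC)c(O)c(C(=O)CCC)c1O | intermediate
16 | pentakis-MOM dimer with (E)-TBS-oxy side chain | CC(C)(C)[Si](C)(C)OC/C(C)=C/Cc1c(OCOC)c(Cc2c(OCOC)c(C(C)=O)c(OCOC)c(C)c2OC)c(OCOC)c(C(=O)CCC)c1OCOC | intermediate
17 | pentakis-MOM (E)-primary allylic alcohol | OC/C(C)=C/Cc1c(OCOC)c(Cc2c(OCOC)c(C(C)=O)c(OCOC)c(C)c2OC)c(OCOC)c(C(=O)CCC)c1OCOC | intermediate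
18 | pentakis-MOM (2R,3R)-2,3-epoxy alcohol | OC[C@@]1(C)O[C@@H]1Cc1c(OCOC)c(Cc2c(OCOC)c(C(C)=O)c(OCOC)c(C)c2OC)c(OCOC)c(C(=O)CCC)c1OCOC | intermediate
19 | pentakis-MOM epoxy iodide (C2 S, C3 R) | IC[C@@]1(C)O[C@@H]1Cc1c(OCOC)c(Cc2c(OCOC)c(C(C)=O)c(OCOC)c(C)c2OC)c(OCOC)c(C(=O)CCC)c1OCOC | intermediate
20 | iodozinc alkoxide of 21 | C=C(C)[C@H](O[Zn]I)Cc1c(OCOC)c(Cc2c(OCOC)c(C(C)=O)c(OCOC)c(C)c2OC)c(OCOC)c(C(=O)CCC)c1OCOC | intermediate
21 | pentakis-MOM (R)-isopropenyl carbinol | C=C(C)[C@H](O)Cc1c(OCOC)c(Cc2c(OCOC)c(C(C)=O)c(OCOC)c(C)c2OC)c(OCOC)c(C(=O)CCC)c1OCOC | intermediate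
22 | hexakis(trimethylsilyl) ether of 23 | C=C(C)[C@H](O[Si](C)(C)C)Cc1c(O[Si](C)(C)C)c(Cc2c(O[Si](C)(C)C)c(C(C)=O)c(O[Si](C)(C)C)c(C)c2OC)c(O[Si](C)(C)C)c(C(=O)CCC)c1O[Si](C)(C)C | intermediate
23 | 1-{3-[(3-acetyl-2,4-dihydroxy-6-methoxy-5-methylphenyl)methyl]-2,4,6-trihydroxy-5-[(2R)-2-hydroxy-3-methylbut-3-en-1-yl]phenyl}butan-1-one | C=C(C)[C@H](O)Cc1c(O)c(Cc2c(O)c(C(C)=O)c(O)c(C)c2OC)c(O)c(C(=O)CCC)c1O | target

**Total step count:** 13.
**Longest linear sequence:** 10 steps (1 → 2 → 3 → 6 → 15 → 16 → 17 → 18 → 19 → 21 → 23). The branch from 7 is equally long.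

**Steps most likely to fail**

**Step 13, fivefold acetal cleavage on a substrate that already holds the allylic carbinol.**
- What may go wrong: cleavage may stall at the crowded acetals. The silyl triflate may ionise the allylic C–O bond, or it may trigger attack of a freed ortho phenol on the side chain. Material or configuration would then be lost.
- Fallback: the deprotection is moved ahead of the unmasking, so that no alkene exists while acid is present.
- Setting out from 19, dry HCl in Et2O/CH2Cl2 at −30 °C should open the oxirane at its tertiary carbon C2, with the C3–O bond not involved. This gives the pentakis-MOM (2R,3R)-chloro iodo alcohol F1.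
- HCl in MeOH at 40 °C then removes the five MOM groups by ordinary acid methanolysis and should give the pentaphenol chloro iodo alcohol F2.
- Zinc dust in EtOH at room temperature finally removes the vicinal chlorine and iodine (classical zinc dehalogenation). This creates CH2=C(CH3) next to the untouched carbinol and returns to the route at 23.
- Products in which methanol or an ortho phenol has taken C2 in place of chloride are β-alkoxy or β-aryloxy iodides. They should collapse to the same alkene with zinc (Boord-type elimination).

**Step 7, union of the two rings.**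
- What may go wrong: at the temperature needed for amine loss the new aryl–CH2 bond may form reversibly. The ring partners would then exchange and symmetrical dimers would build up. Amine loss itself may also be sluggish.
- Fallback: the roles of the rings are exchanged.
- Setting out from 13, a Mannich reaction with 4 and dimethylamine (as in step 3) at the last free ring A carbon should give the ring A Mannich base F3.
- The aminomethyl group of F3 is flanked by a hydroxyl that is not chelated to a ketone. Amine loss to the ring A ortho-quinone methide F4 should therefore set in at lower temperature.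
- This species is intercepted by an excess of the cheap monomer 3 at its only free carbon, which returns to the route at 15.

**Step 6, mono-C-alkylation of ring A.**
- What may go wrong: O-alkylation and a second ring alkylation compete with the wanted attack, and unchanged nucleophile has to be separated.
- Fallback: the bridge is made first and the side chain second, with π-allyl chemistry in place of SN2.
- Setting out from 6 and an excess of 11 (dioxane, 80 °C, as in step 7), the side-chain-free dimer F5 is made. It has a single unsubstituted ring carbon, so a second aromatic alkylation is impossible.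
- It is then allylated with 10 under Tsuji–Trost conditions (Pd(PPh3)4 as source of zerovalent palladium, K2CO3, THF, rt).
- Aryl allyl ethers formed by O-attack are re-ionised by the catalyst and drain to the C-allylated product. Attack occurs at the unsubstituted terminus of the π-allyl unit with the E geometry kept, and the route is rejoined at 15.

**Further compounds**
F1 | step 13 | 1-{3-[(3-acetyl-6-methoxy-2,4-bis(methoxymethoxy)-5-methylphenyl)methyl]-5-[(2R,3R)-3-chloro-2-hydroxy-4-iodo-3-methylbutyl]-2,4,6-tris(methoxymethoxy)phenyl}butan-1-one | IC[C@]([C@H](O)Cc1c(OCOC)c(Cc2c(OCOC)c(C(C)=O)c(OCOC)c(C)c2OC)c(OCOC)c(C(=O)CCC)c1OCOC)(C)Cl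
F2 | step 13 | 1-{3-[(3-acetyl-2,4-dihydroxy-6-methoxy-5-methylphenyl)methyl]-5-[(2R,3R)-3-chloro-2-hydroxy-4-iodo-3-methylbutyl]-2,4,6-trihydroxyphenyl}butan-1-one | IC[C@]([C@H](O)Cc1c(O)c(Cc2c(O)c(C(C)=O)c(O)c(C)c2OC)c(O)c(C(=O)CCC)c1O)(C)Cl
F3 | step 7 | 1-{3-[(2E)-4-(tert-butyldimethylsilyloxy)-3-methylbut-2-en-1-yl]-5-[(dimethylamino)methyl]-2,4,6-trihydroxyphenyl}butan-1-one | CC(C)(C)[Si](C)(C)OC/C(C)=C/Cc1c(O)c(CN(C)C)c(O)c(C(=O)CCC)c1O
F4 | step 7 | 4-butanoyl-2-[(2E)-4-(tert-butyldimethylsilyloxy)-3-methylbut-2-en-1-yl]-3,5-dihydroxy-6-methylidenecyclohexa-2,4-dien-1-one | C=C1C(=O)C(C/C=C(\C)CO[Si](C)(C)C(C)(C)C)=C(O)C(C(=O)CCC)=C1O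
F5 | step 6 | 1-{3-[(3-acetyl-2,4-dihydroxy-6-methoxy-5-methylphenyl)methyl]-2,4,6-trihydroxyphenyl}butan-1-one | CCCC(=O)c1c(O)cc(O)c(Cc2c(O)c(C(C)=O)c(O)c(C)c2OC)c1O
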